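**Retrosynthetic overview** (isochromenone numbering C1–C8a; side chain C1′–C7′)

1. The carbocycle is closed last: C4a=C5 by intramolecular aldol condensation of a C5 methyl ketone onto the carbonyl of a 2,3-dihydro-4H-pyran-4-one (pyran ring first, carbocycle second).
2. C6–C7: chelate-controlled addition of an acetyl anion equivalent to an α-hydroxy methyl ketone sets C7.
3. C8–C8a (key step): catalytic asymmetric Mukaiyama-type aldol of a 4-siloxy-2H-pyran with methylglyoxal sets C8 and C8a.
4. Pyranone ring: C-acylation/O-alkylation of the side-chain methyl enone with 3-chloropropanoyl chloride; the enone comes from cross-metathesis of a vinyl diol with methyl vinyl ketone.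
5. Side-chain stereotriad: organocatalytic (Z)-crotylboration of methylglyoxal (first stereocentres), hydrogenation, chelate-controlled vinyl Grignard addition.

Assumption: anhydrous monomeric methylglyoxal, freshly distilled from the commercial 40% aqueous solution, is used, and the chiral catalyst of step 1 is named in the enantiomeric form expected by analogy with published face selectivities (its mirror image is used if the first run shows the opposite sense); in step 8 the catalyst enantiomer that gives 19 is chosen by trial.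

**Step 1**
Reactants: 1 methylglyoxal (2-oxopropanal); 2 (Z)-crotylboronic acid pinacol ester
Product: 4 (3R,4S)-3-hydroxy-4-methylhex-5-en-2-one, via pinacol borate ester 3 (not isolated)
Conditions: (R)-TRIP [(R)-3,3′-bis(2,4,6-triisopropylphenyl)-1,1′-binaphthyl-2,2′-diyl hydrogen phosphate] (5 mol %), 4 Å MS, toluene, −30 °C; aqueous work-up
Reagents that add atoms: (Z)-crotylboronic acid pinacol ester 2, C/C=C\CB1OC(C)(C)C(C)(C)O1
Why: The chiral phosphoric acid hydrogen-bonds to a boronate oxygen in the closed chair transition state of the allylboration, so the aldehyde carbonyl of 1 is attacked on one face only, the Z geometry fixing the syn relation of C3–OH and C4–Me and the catalyst the absolute sense (organocatalytic asymmetric crotylboration).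

**Step 2**
Reactants: 4 (3R,4S)-3-hydroxy-4-methylhex-5-en-2-one
Product: 5 (3R,4S)-3-hydroxy-4-methylhexan-2-one
Conditions: H2 (1 atm), 5% palladium on carbon (Pd/C), EtOAc, rt
Reagents that add atoms: none
Why: Heterogeneous catalytic hydrogenation saturates the monosubstituted alkene only, turning the vinyl group into the ethyl group without touching the ketone or either stereocentre.

**Step 3**
Reactants: 5 (3R,4S)-3-hydroxy-4-methylhexan-2-one; 6 vinylmagnesium bromide
Product: 8 (3R,4R,5S)-3,5-dimethylhept-1-ene-3,4-diol, via magnesium alkoxide chelate 7 (not isolated)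
Conditions: CH2=CHMgBr (2.5 equiv), THF, −78 °C; aq NH4Cl
Reagents that add atoms: vinylmagnesium bromide 6, C=C[Mg]Br
Why: The first equivalent forms the five-membered magnesium chelate 7 and the second adds to the ketone from the face of the small α-hydrogen, anti to the sec-butyl group (Cram chelate-controlled Grignard addition), which sets the tertiary carbinol 3R syn to the C4 hydroxyl.

**Step 4**
Reactants: 8 (3R,4R,5S)-3,5-dimethylhept-1-ene-3,4-diol; 9 methyl vinyl ketone (but-3-en-2-one)
Product: 10 (3E,5R,6R,7S)-5,6-dihydroxy-5,7-dimethylnon-3-en-2-one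
Conditions: 9 (3 equiv), second-generation Hoveyda–Grubbs catalyst RuCl2(H2IMes)(=CH–C6H4-2-O-i-Pr) (5 mol %), CH2Cl2, 40 °C
Reagents that add atoms: methyl vinyl ketone 9, CC(=O)C=C
Why: Olefin cross-metathesis between the slowly homodimerising tertiary allylic alcohol and the electron-poor enone gives the heterodimer as the E-enone under thermodynamic control, with ethene lost.

**Step 5**
Reactants: 10 (3E,5R,6R,7S)-5,6-dihydroxy-5,7-dimethylnon-3-en-2-one; 11 triethylsilyl trifluoromethanesulfonate
Product: 12 (3E,5R,6R,7S)-5,7-dimethyl-5,6-bis(triethylsilyloxy)non-3-en-2-one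
Conditions: Et3SiOTf (2.4 equiv), 2,6-lutidine, CH2Cl2, −78 → 0 °C
Reagents that add atoms: triethylsilyl trifluoromethanesulfonate 11, CC[Si](CC)(CC)OS(=O)(=O)C(F)(F)F
Why: The silyl triflate silylates both the secondary and the hindered tertiary hydroxyl, while the weak base 2,6-lutidine leaves the enone unenolised (silyl ether protection).

**Step 6**
Reactants: 12 bis(triethylsilyl) ether of 10; 13 3-chloropropanoyl chloride
Product: 15 6-[(1E,3R,4R,5S)-3,5-dimethyl-3,4-bis(triethylsilyloxy)hept-1-en-1-yl]-2,3-dihydro-4H-pyran-4-one, via chloro diketone 14 (not isolated)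
Conditions: MgBr2·OEt2, i-Pr2NEt, 13, CH2Cl2, 0 °C → rt; then DBU, rt
Reagents that add atoms: 3-chloropropanoyl chloride 13, ClCCC(Cl)=O
Why: Soft enolisation of the methyl ketone gives a magnesium enolate that is C-acylated to the 1,3-diketone 14, whose enol oxygen then displaces the primary chloride in a 6-exo-tet O-alkylation and so closes the pyranone ring (Claisen-type acylation followed by intramolecular Williamson-type cyclisation).

**Step 7**
Reactants: 15 side-chain dihydropyranone; 16 trimethylsilyl trifluoromethanesulfonate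
Product: 17 6-[(1E,3R,4R,5S)-3,5-dimethyl-3,4-bis(triethylsilyloxy)hept-1-en-1-yl]-4-(trimethylsilyloxy)-2H-pyran
Conditions: Me3SiOTf, Et3N, Et2O, −78 → −30 °C; cold filtration under argon, used at once
Reagents that add atoms: trimethylsilyl trifluoromethanesulfonate 16, C[Si](C)(C)OS(=O)(=O)C(F)(F)F
Why: Soft enolisation at the only enolisable position (the C3 methylene next to the carbonyl) gives the cross-conjugated Danishefsky-type silyl dienol ether, which is kept cold to prevent electrocyclic ring opening of the 2H-pyran (silyl enol ether formation).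

**Step 8**
Reactants: 17 4-(trimethylsilyloxy)-2H-pyran; 1 methylglyoxal
Product: 19 (3S)-6-[(1E,3R,4R,5S)-3,5-dimethyl-3,4-bis(triethylsilyloxy)hept-1-en-1-yl]-3-[(1R)-1-hydroxy-2-oxopropyl]-2,3-dihydro-4H-pyran-4-one, via trimethylsilyl ether 18 (not isolated)
Conditions: 1 (freshly distilled, 1.5 equiv), 3,3′-bis[3,5-bis(trifluoromethyl)phenyl]-1,1′-binaphthyl-2,2′-disulfonimide (5 mol %, enantiomer chosen for (3S,1′R)-19), Et2O, −78 °C; then citric acid, MeOH, 0 °C
Reagents that add atoms: methylglyoxal 1, CC(=O)C=O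
Why: Proposed new method: the N-silylated chiral disulfonimide (a silylium Lewis acid paired with a chiral counteranion) activates the aldehyde carbonyl of 1, and the electron-rich ring carbon C3 of the cyclic 1-oxy-3-siloxydiene 17 attacks it through an endo, [4+2]-like transition state inside the chiral ion pair, so the anti relation of the new C3 and C1′ stereocentres follows from the endo topology and their absolute configuration (3S,1′R) from the catalyst, with silyl transfer releasing 18 and regenerating the catalyst; the closest known reaction type is the disulfonimide-catalysed Mukaiyama aldol and hetero-Diels–Alder reaction of acyclic silyl ketene acetals and siloxydienes with aldehydes, which has not been shown for a siloxy-2H-pyran or for creating two adjacent stereocentres at a ring carbon.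

**Step 9**
Reactants: 19 anti aldol; 20 ethyl vinyl ether; 21 water
Product: 24 (3S)-3-[(1R,2S)-1,2-dihydroxy-2-methyl-3-oxobutyl]-6-[(1E,3R,4R,5S)-3,5-dimethyl-3,4-bis(triethylsilyloxy)hept-1-en-1-yl]-2,3-dihydro-4H-pyran-4-one, via 1-ethoxyvinyllithium 22 (not isolated), via enol ether adduct 23 (not isolated)
Conditions: 20, t-BuLi, THF, −78 → 0 °C; then 19 precomplexed with MgBr2·OEt2, THF–CH2Cl2, −78 °C; then 0.5 M HCl, THF, 0 °C
Reagents that add atoms: ethyl vinyl ether 20, C=COCC; water 21, O
Why: Magnesium bridges the C1′ alkoxide and the neighbouring ketone, so the ethoxyvinyl nucleophile adds to the more electrophilic methyl ketone (not the vinylogous ester) from the face of the α-hydrogen (Cram chelate-controlled addition of an acetyl anion equivalent), which sets the tertiary carbinol 2′S syn to the C1′ hydroxyl, and mild acid hydrolysis of the enol ether unveils the methyl ketone.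

**Step 10**
Reactants: 24 methyl ketone diol
Product: 26 (7S,8R,8aS)-3-[(1E,3R,4R,5S)-3,5-dimethyl-3,4-bis(triethylsilyloxy)hept-1-en-1-yl]-7,8-dihydroxy-7-methyl-1,7,8,8a-tetrahydro-6H-isochromen-6-one, via aldol adduct 25 (not isolated)
Conditions: LiN(SiMe3)2 (3.3 equiv), THF, −78 → −20 °C; AcOH; then PPTS (cat.), CH2Cl2, rt
Reagents that add atoms: none
Why: The kinetic methyl ketone enolate adds to the vinylogous ester carbonyl through a six-membered transition state and the tertiary allylic alcohol 25 loses water under mild acid to give the fully conjugated dienone (intramolecular aldol condensation), with no stereocentre created or touched.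

**Step 11**
Reactants: 26 bis(triethylsilyl) ether of the target
Product: 27 (7S,8R,8aS)-3-[(1E,3R,4R,5S)-3,4-dihydroxy-3,5-dimethylhept-1-en-1-yl]-7,8-dihydroxy-7-methyl-1,7,8,8a-tetrahydro-6H-isochromen-6-one
Conditions: HF·pyridine, pyridine, THF, 0 °C → rt
Reagents that add atoms: none
Why: Buffered fluoride cleaves both triethylsilyl ethers under non-basic conditions that spare the α-ketol, the dienyl ether and the tertiary allylic alcohol (silyl ether deprotection).

**Compound list**

1 | methylglyoxal (2-oxopropanal) | CC(=O)C=O | starting material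
2 | (Z)-crotylboronic acid pinacol ester, 2-[(2Z)-but-2-en-1-yl]-4,4,5,5-tetramethyl-1,3,2-dioxaborolane | C/C=C\CB1OC(C)(C)C(C)(C)O1 | starting material
3 | 4,4,5,5-tetramethyl-2-{[(3R,4S)-4-methyl-2-oxohex-5-en-3-yl]oxy}-1,3,2-dioxaborolane | C=C[C@H](C)[C@@H](OB1OC(C)(C)C(C)(C)O1)C(C)=O | intermediate
4 | (3R,4S)-3-hydroxy-4-methylhex-5-en-2-one | C=C[C@H](C)[C@@H](O)C(C)=O | intermediate
5 | (3R,4S)-3-hydroxy-4-methylhexan-2-one | CC[C@H](C)[C@@H](O)C(C)=O | intermediate
6 | vinylmagnesium bromide | C=C[Mg]Br | starting material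
7 | bromo{[(3R,4S)-4-methyl-2-oxohexan-3-yl]oxy}magnesium (five-membered chelate) | CC[C@H](C)[C@@H](O[Mg]Br)C(C)=O | intermediate
8 | (3R,4R,5S)-3,5-dimethylhept-1-ene-3,4-diol | CC[C@H](C)[C@@H](O)[C@](C)(O)C=C | intermediate
9 | methyl vinyl ketone (but-3-en-2-one) | CC(=O)C=C | starting material
10 | (3E,5R,6R,7S)-5,6-dihydroxy-5,7-dimethylnon-3-en-2-one | CC[C@H](C)[C@@H](O)[C@](C)(O)/C=C/C(C)=O | intermediate
11 | triethylsilyl trifluoromethanesulfonate | CC[Si](CC)(CC)OS(=O)(=O)C(F)(F)F | starting material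
12 | (3E,5R,6R,7S)-5,7-dimethyl-5,6-bis(triethylsilyloxy)non-3-en-2-one | CC[C@H](C)[C@@H](O[Si](CC)(CC)CC)[C@](C)(O[Si](CC)(CC)CC)/C=C/C(C)=O | intermediate
13 | 3-chloropropanoyl chloride | ClCCC(Cl)=O | starting material
14 | (6E,8R,9R,10S)-1-chloro-8,10-dimethyl-8,9-bis(triethylsilyloxy)dodec-6-ene-3,5-dione | CC[C@H](C)[C@@H](O[Si](CC)(CC)CC)[C@](C)(O[Si](CC)(CC)CC)/C=C/C(=O)CC(=O)CCCl | intermediate
15 | 6-[(1E,3R,4R,5S)-3,5-dimethyl-3,4-bis(triethylsilyloxy)hept-1-en-1-yl]-2,3-dihydro-4H-pyran-4-one | CC[C@H](C)[C@@H](O[Si](CC)(CC)CC)[C@](C)(O[Si](CC)(CC)CC)/C=C/C1=CC(=O)CCO1 | intermediate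
16 | trimethylsilyl trifluoromethanesulfonate | C[Si](C)(C)OS(=O)(=O)C(F)(F)F | starting material
17 | 6-[(1E,3R,4R,5S)-3,5-dimethyl-3,4-bis(triethylsilyloxy)hept-1-en-1-yl]-4-(trimethylsilyloxy)-2H-pyran | CC[C@H](C)[C@@H](O[Si](CC)(CC)CC)[C@](C)(O[Si](CC)(CC)CC)/C=C/C1=CC(O[Si](C)(C)C)=CCO1 | intermediate
18 | (3S)-6-[(1E,3R,4R,5S)-3,5-dimethyl-3,4-bis(triethylsilyloxy)hept-1-en-1-yl]-3-[(1R)-2-oxo-1-(trimethylsilyloxy)propyl]-2,3-dihydro-4H-pyran-4-one | CC[C@H](C)[C@@H](O[Si](CC)(CC)CC)[C@](C)(O[Si](CC)(CC)CC)/C=C/C1=CC(=O)[C@H]([C@@H](O[Si](C)(C)C)C(C)=O)CO1 | intermediate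
19 | (3S)-6-[(1E,3R,4R,5S)-3,5-dimethyl-3,4-bis(triethylsilyloxy)hept-1-en-1-yl]-3-[(1R)-1-hydroxy-2-oxopropyl]-2,3-dihydro-4H-pyran-4-one | CC[C@H](C)[C@@H](O[Si](CC)(CC)CC)[C@](C)(O[Si](CC)(CC)CC)/C=C/C1=CC(=O)[C@H]([C@@H](O)C(C)=O)CO1 | intermediate
20 | ethyl vinyl ether | C=COCC | starting material
21 | water | O | starting material
22 | 1-ethoxyvinyllithium | [Li]C(=C)OCC | intermediate
23 | (3S)-6-[(1E,3R,4R,5S)-3,5-dimethyl-3,4-bis(triethylsilyloxy)hept-1-en-1-yl]-3-[(1R,2S)-3-ethoxy-1,2-dihydroxy-2-methylbut-3-en-1-yl]-2,3-dihydro-4H-pyran-4-one | CC[C@H](C)[C@@H](O[Si](CC)(CC)CC)[C@](C)(O[Si](CC)(CC)CC)/C=C/C1=CC(=O)[C@H]([C@@H](O)[C@](C)(O)C(=C)OCC)CO1 | intermediate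
24 | (3S)-3-[(1R,2S)-1,2-dihydroxy-2-methyl-3-oxobutyl]-6-[(1E,3R,4R,5S)-3,5-dimethyl-3,4-bis(triethylsilyloxy)hept-1-en-1-yl]-2,3-dihydro-4H-pyran-4-one | CC[C@H](C)[C@@H](O[Si](CC)(CC)CC)[C@](C)(O[Si](CC)(CC)CC)/C=C/C1=CC(=O)[C@H]([C@@H](O)[C@](C)(O)C(C)=O)CO1 | intermediate
25 | (7S,8R,8aS)-3-[(1E,3R,4R,5S)-3,5-dimethyl-3,4-bis(triethylsilyloxy)hept-1-en-1-yl]-4a,7,8-trihydroxy-7-methyl-1,4a,5,7,8,8a-hexahydro-6H-isochromen-6-one (C4a epimers, centre lost in the dehydration) | CC[C@H](C)[C@@H](O[Si](CC)(CC)CC)[C@](C)(O[Si](CC)(CC)CC)/C=C/C1=CC2(O)CC(=O)[C@@](C)(O)[C@H](O)[C@@H]2CO1 | intermediate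
26 | (7S,8R,8aS)-3-[(1E,3R,4R,5S)-3,5-dimethyl-3,4-bis(triethylsilyloxy)hept-1-en-1-yl]-7,8-dihydroxy-7-methyl-1,7,8,8a-tetrahydro-6H-isochromen-6-one | CC[C@H](C)[C@@H](O[Si](CC)(CC)CC)[C@](C)(O[Si](CC)(CC)CC)/C=C/C1=CC2=CC(=O)[C@@](C)(O)[C@H](O)[C@@H]2CO1 | intermediate
27 | (7S,8R,8aS)-3-[(1E,3R,4R,5S)-3,4-dihydroxy-3,5-dimethylhept-1-en-1-yl]-7,8-dihydroxy-7-methyl-1,7,8,8a-tetrahydro-6H-isochromen-6-one | CC[C@H](C)[C@@H](O)[C@](C)(O)/C=C/C1=CC2=CC(=O)[C@@](C)(O)[C@H](O)[C@@H]2CO1 | target

**Total step count:** 11. **Longest linear sequence:** 11 steps (1 → 27; the route is linear and every other input is commercial).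

**Steps most likely to fail**

Step 8, the proposed new aldol. The siloxy-2H-pyran 17 may ring-open before it reacts, and the anti ratio or the face selectivity of an untested catalyst–substrate pair may be poor. The fallback uses known chemistry, a lithium aldol reaction. It sets out from 15, which is deprotonated with LiN(i-Pr)2 in THF at −78 °C to the lithium enolate of 15 F3 and trapped at −78 °C with 1. The closed Zimmerman–Traxler transition state of the ring (E)-enolate gives the anti aldols, that is 19 together with its mirror-configured aldol (3R)-6-[(1E,3R,4R,5S)-3,5-dimethyl-3,4-bis(triethylsilyloxy)hept-1-en-1-yl]-3-[(1S)-1-hydroxy-2-oxopropyl]-2,3-dihydro-4H-pyran-4-one F4. Because the side chain is enantiopure these two are diastereomers and are separated by chromatography, and the route is rejoined at 19.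

Step 1, the first stereocentres. The very electrophilic α-keto aldehyde may undergo fast uncatalysed crotylboration, which would erode the ee. The fallback replaces catalyst control by reagent control. It sets out from 1, which is treated in toluene with 4 Å molecular sieves at −78 °C with a stoichiometric amount of the known tartrate-modified boronate diisopropyl (4S,5S)-2-[(2Z)-but-2-en-1-yl]-1,3,2-dioxaborolane-4,5-dicarboxylate F1. The chair transition state again gives the syn adduct, first as the tartrate borate ester diisopropyl (4S,5S)-2-{[(3R,4S)-4-methyl-2-oxohex-5-en-3-yl]oxy}-1,3,2-dioxaborolane-4,5-dicarboxylate F2, which is hydrolysed on aqueous work-up to 4, where the route is rejoined.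

Step 10, the carbocycle closure. Under base the β-hydroxy ketone 24 can undergo retro-aldol cleavage or epimerise at C3 before the enolate adds to the poorly electrophilic vinylogous ester carbonyl. The fallback is an acid-mediated closure that uses the enol ether as the nucleophile. It sets out from 19: the addition of step 9 is quenched with aqueous NaHCO3 instead of acid so that the enol ether 23 is isolated, and 23 is treated with BF3·OEt2 in CH2Cl2 at −78 → 0 °C. The Lewis acid activates the vinylogous ester carbonyl, the ethoxyvinyl group attacks it in an intramolecular Mukaiyama-type aldol addition, and loss of ethanol and water gives 26 directly, where the route is rejoined; no compound outside the compound list is made (F0).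

**Further compounds**

F1 | step 1 | diisopropyl (4S,5S)-2-[(2Z)-but-2-en-1-yl]-1,3,2-dioxaborolane-4,5-dicarboxylate | C/C=C\CB1O[C@H](C(=O)OC(C)C)[C@@H](C(=O)OC(C)C)O1
F2 | step 1 | diisopropyl (4S,5S)-2-{[(3R,4S)-4-methyl-2-oxohex-5-en-3-yl]oxy}-1,3,2-dioxaborolane-4,5-dicarboxylate | C=C[C@H](C)[C@@H](OB1O[C@H](C(=O)OC(C)C)[C@@H](C(=O)OC(C)C)O1)C(C)=O
F3 | step 8 | lithium enolate of 15, lithium 6-[(1E,3R,4R,5S)-3,5-dimethyl-3,4-bis(triethylsilyloxy)hept-1-en-1-yl]-2H-pyran-4-olate | CC[C@H](C)[C@@H](O[Si](CC)(CC)CC)[C@](C)(O[Si](CC)(CC)CC)/C=C/C1=CC(O[Li])=CCO1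
F4 | step 8 | (3R)-6-[(1E,3R,4R,5S)-3,5-dimethyl-3,4-bis(triethylsilyloxy)hept-1-en-1-yl]-3-[(1S)-1-hydroxy-2-oxopropyl]-2,3-dihydro-4H-pyran-4-one | CC[C@H](C)[C@@H](O[Si](CC)(CC)CC)[C@](C)(O[Si](CC)(CC)CC)/C=C/C1=CC(=O)[C@@H]([C@H](O)C(C)=O)CO1
F0 | step 10 | none | none
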